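## Retrosynthetic overview

1. Feature: in ring A of the chromene (C4a, C5, C6, C7, C8, C8a), C5–OH, the C6 acyl carbon and C7–OMe stand side by side. C8–H, the C8a–O1 oxygen and the C4a–C4 carbon follow them. A vinylketene and a methoxyalkyne leave exactly this substitution pattern.
2. Late disconnections: the pyran ring (O1–C2) is opened to the 3'-prenyl-2',4'-dihydroxychalcone, and the enone is traced back to a silyl-protected allylic carbinol.
3. Key disconnection: C5–C6 and C7–C8. The pentasubstituted phenol (C8 keeps its hydrogen) comes from a 3-silyloxy-4-prenylcyclobutenone (C5, C8, C8a, C4a) and a methoxyalkyne (C6, C7, the three-carbon chain, ring B).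
4. The cyclobutenone comes from prenylketene and (triisopropylsilyloxy)ethyne by [2+2] addition. The alkyne comes from lithium methoxyacetylide and 4-methoxycinnamaldehyde, followed by silylation.
5. Ring order: ring B is bought, then the four-membered carrier ring is made, then ring A (step 6), then the pyran ring (step 9).

Key step: step 6

Assumption: (triisopropylsilyloxy)ethyne is not a catalogue compound. It is therefore made from acetylene by the peroxide oxidation and O-silylation protocol that serves for substituted silyl ynol ethers.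

## Route

Step 1
Reactants: 1 5-methylhex-4-enoic acid
Product: 2 5-methylhex-4-enoyl chloride
Conditions: (COCl)2, DMF (cat.), CH2Cl2, 0 °C → rt; distillation
Reagents that add atoms: oxalyl chloride ClC(=O)C(=O)Cl
Why: Vilsmeier-type activation of the acid by oxalyl chloride and DMF gives the acid chloride under mild conditions that should leave the trisubstituted alkene untouched, since everything else leaves as gas.

Step 2
Reactants: 3 acetylene
Product: 6 (triisopropylsilyloxy)ethyne, via lithium acetylide 4 (not isolated), via lithium ethynolate 5 (not isolated)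
Conditions: n-BuLi, THF, −78 °C (acetylene in excess, dilute); t-BuOOLi [from t-BuOOH in decane + LiN(SiMe3)2, THF, −78 °C], −78 → −10 °C; TIPSOTf, −78 → 0 °C; pentane, cold H2O wash
Reagents that add atoms: tert-butyl hydroperoxide CC(C)(C)OO; triisopropylsilyl trifluoromethanesulfonate CC(C)[Si](OS(=O)(=O)C(F)(F)F)(C(C)C)C(C)C
Why: Electrophilic oxygenation of a lithium acetylide by lithium tert-butyl peroxide gives the ynolate, and the bulky, hard silyl triflate should silylate it on oxygen rather than on carbon, which is the standard peroxide route to triisopropylsilyl ynol ethers applied to the parent acetylide.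

Step 3
Reactants: 2 5-methylhex-4-enoyl chloride; 6 (triisopropylsilyloxy)ethyne
Product: 8 racemic 4-(3-methylbut-2-enyl)-3-(triisopropylsilyloxy)cyclobut-2-en-1-one, via prenylketene 7 (not isolated)
Conditions: Et3N, 6 (1.5 equiv), Et2O, slow addition of 2, 0 °C → rt; filtration; Et3N-deactivated silica
Reagents that add atoms: none
Why: Dehydrochlorination gives the aldoketene, which undergoes a ketene–ynol ether [2+2] cycloaddition in which the nucleophilic terminal alkyne carbon bonds to the ketene carbonyl carbon, so that the silyloxy group lands on C3 and the prenyl group on C4, whose new stereocentre forms as a racemate and is erased in step 6.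

Step 4
Reactants: 9 chloroacetaldehyde dimethyl acetal; 10 (E)-4-methoxycinnamaldehyde
Product: 12 racemic (E)-1-methoxy-5-(4-methoxyphenyl)pent-4-en-1-yn-3-ol, via lithium methoxyacetylide 11 (not isolated)
Conditions: LiNEt2 (3.1 equiv, from Et2NH + n-BuLi), THF, 0 °C; then 10, −78 → −20 °C; H2O quench
Reagents that add atoms: none
Why: Two eliminations and one deprotonation of the chloroacetal by the amide base give the lithium alkoxyacetylide, which adds 1,2 to the enal carbonyl as acetylides do, and the carbinol centre forms as a racemate without consequence because it later becomes the ketone carbon.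

Step 5
Reactants: 12 racemic (E)-1-methoxy-5-(4-methoxyphenyl)pent-4-en-1-yn-3-ol
Product: 13 racemic tert-butyl-[(E)-1-methoxy-5-(4-methoxyphenyl)pent-4-en-1-yn-3-yl]oxy-dimethylsilane
Conditions: TBSCl, imidazole, DMF, 0 °C → rt; Et3N-deactivated silica
Reagents that add atoms: tert-butyldimethylsilyl chloride CC(C)(C)[Si](C)(C)Cl
Why: This is a standard imidazole-promoted silylation of a secondary alcohol, run in a basic medium so that the acid-triggered Meyer–Schuster rearrangement of the alkoxypropargylic alcohol cannot start.

Step 6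
Reactants: 8 racemic 4-(3-methylbut-2-enyl)-3-(triisopropylsilyloxy)cyclobut-2-en-1-one; 13 racemic tert-butyl-[(E)-1-methoxy-5-(4-methoxyphenyl)pent-4-en-1-yn-3-yl]oxy-dimethylsilane
Product: 18 racemic 2-[(E)-1-(tert-butyldimethylsilyloxy)-3-(4-methoxyphenyl)prop-2-enyl]-3-methoxy-6-(3-methylbut-2-enyl)-5-(triisopropylsilyloxy)phenol, via vinylketene 14 (not isolated), via vinylcyclobutenone adduct 15 (not isolated), via dienylketene 16 (not isolated), via cyclohexadienone tautomer 17 (not isolated)
Conditions: 13 (1.3 equiv), toluene, 100 °C, slow addition of 8, Ar, base-washed sealed vessel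
Reagents that add atoms: none
Why: Heat opens 8 by conrotatory four-electron electrocyclic cleavage of its C1–C4 bond to vinylketene 14, whose ketene C=C adds 13 in a [2+2] step that joins the chain-bearing alkyne carbon to the ketene carbonyl carbon (C5–C6) and the methoxy-bearing carbon to the ketene α-carbon (C7–C8), giving 15. A second four-electron opening turns 15 into dienylketene 16, ring A closes by disrotatory six-electron electrocyclisation between the ketene carbon (C5) and the prenyl-bearing terminus (C4a), and tautomerisation of dienone 17 gives phenol 18. The closest known reaction type is the Danheiser benzannulation of cyclobutenones with alkoxy- and silyloxyalkynes, which tolerates branching next to the alkyne. No stereocentre of the target is made, because the C4 centre of 8 and the ring centres of 15 and 17 vanish on aromatisation and the carbinol centre of 13 is carried as a racemate until step 8 removes it. The selectivity needed is the orientation of the ketene–alkyne addition, which the polarisation of the ynol ether secures (the methoxy group makes the chain-bearing carbon the nucleophile), while the styryl and prenyl alkenes are far poorer ketenophiles. Acid-free conditions, the lowest workable temperature and slow feeding of 8 are chosen to hold back loss of silanol from the new ortho-hydroxybenzyl silyl ether and acylation of 18 by 14.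

Step 7
Reactants: 18 racemic 2-[(E)-1-(tert-butyldimethylsilyloxy)-3-(4-methoxyphenyl)prop-2-enyl]-3-methoxy-6-(3-methylbut-2-enyl)-5-(triisopropylsilyloxy)phenol
Product: 19 racemic 4-[(E)-1-hydroxy-3-(4-methoxyphenyl)prop-2-enyl]-5-methoxy-2-(3-methylbut-2-enyl)benzene-1,3-diol
Conditions: Bu4NF (3 equiv), THF, 0 °C; pH 7 phosphate buffer work-up; crude material used at once
Reagents that add atoms: none
Why: Fluoride-driven desilylation cleaves the aryl triisopropylsilyl ether and the secondary tert-butyldimethylsilyl ether in a basic medium, in which ortho-hydroxyaryl allylic carbinols persist, and the neutral work-up and immediate use avoid the acid-induced dehydrative ring closure.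

Step 8
Reactants: 19 racemic 4-[(E)-1-hydroxy-3-(4-methoxyphenyl)prop-2-enyl]-5-methoxy-2-(3-methylbut-2-enyl)benzene-1,3-diol
Product: 20 (E)-1-[2,4-dihydroxy-6-methoxy-3-(3-methylbut-2-enyl)phenyl]-3-(4-methoxyphenyl)prop-2-en-1-one
Conditions: activated MnO2 (excess), CH2Cl2, rt; filtration through Celite
Reagents that add atoms: none
Why: MnO2 oxidation is selective for allylic and benzylic alcohols, the carbinol here being both, and the enone formed gains conjugation and a hydrogen bond from the C5 hydroxyl.

Step 9
Reactants: 20 (E)-1-[2,4-dihydroxy-6-methoxy-3-(3-methylbut-2-enyl)phenyl]-3-(4-methoxyphenyl)prop-2-en-1-one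
Product: 22 target, via ortho-quinone methide 21 (not isolated)
Conditions: DDQ (1.1 equiv), 1,4-dioxane, 80 °C
Reagents that add atoms: none
Why: In this DDQ oxidative cyclisation of an ortho-prenylphenol, hydride abstraction from the benzylic CH2 gives the ortho-quinone methide, which closes by oxa-six-electron electrocyclisation, and the C8a hydroxyl takes part because the C5 hydroxyl is tied up in the chelate with the ketone, as is usual for 3'-prenyl-2',4'-dihydroxychalcones.

## Compound list

1 | 5-methylhex-4-enoic acid | CC(C)=CCCC(=O)O | starting material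
2 | 5-methylhex-4-enoyl chloride | CC(C)=CCCC(=O)Cl | intermediate
3 | acetylene | C#C | starting material
4 | lithium acetylide | [Li]C#C | intermediate
5 | lithium ethynolate | [Li]OC#C | intermediate
6 | (triisopropylsilyloxy)ethyne | C#CO[Si](C(C)C)(C(C)C)C(C)C | intermediate
7 | 5-methylhexa-1,4-dien-1-one (prenylketene) | CC(C)=CCC=C=O | intermediate
8 | racemic 4-(3-methylbut-2-enyl)-3-(triisopropylsilyloxy)cyclobut-2-en-1-one | CC(C)=CCC1C(=O)C=C1O[Si](C(C)C)(C(C)C)C(C)C | intermediate
9 | chloroacetaldehyde dimethyl acetal | COC(CCl)OC | starting material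
10 | (E)-4-methoxycinnamaldehyde | COc1ccc(/C=C/C=O)cc1 | starting material
11 | lithium methoxyacetylide | [Li]C#COC | intermediate
12 | racemic (E)-1-methoxy-5-(4-methoxyphenyl)pent-4-en-1-yn-3-ol | COC#CC(O)/C=C/c1ccc(OC)cc1 | intermediate
13 | racemic tert-butyl-[(E)-1-methoxy-5-(4-methoxyphenyl)pent-4-en-1-yn-3-yl]oxy-dimethylsilane | COC#CC(O[Si](C)(C)C(C)(C)C)/C=C/c1ccc(OC)cc1 | intermediate
14 | 7-methyl-3-(triisopropylsilyloxy)octa-1,3,6-trien-1-one, prenyl group turned outward (vinylketene) | O=C=C/C(O[Si](C(C)C)(C(C)C)C(C)C)=C/CC=C(C)C | intermediate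
15 | 2-[(E)-1-(tert-butyldimethylsilyloxy)-3-(4-methoxyphenyl)prop-2-enyl]-3-methoxy-4-[5-methyl-1-(triisopropylsilyloxy)hexa-1,4-dienyl]cyclobut-2-en-1-one, racemic diastereomer mixture | O=C1C(C(O[Si](C)(C)C(C)(C)C)/C=C/c2ccc(OC)cc2)=C(OC)C1/C(O[Si](C(C)C)(C(C)C)C(C)C)=C/CC=C(C)C | intermediate
16 | racemic dienylketene, O=C=C(side chain)–C(OMe)=CH–C(OTIPS)=CH–CH2CH=CMe2, central alkene cis | O=C=C(C(O[Si](C)(C)C(C)(C)C)/C=C/c1ccc(OC)cc1)/C(OC)=C\C(O[Si](C(C)C)(C(C)C)C(C)C)=C\CC=C(C)C | intermediate
17 | 2-[(E)-1-(tert-butyldimethylsilyloxy)-3-(4-methoxyphenyl)prop-2-enyl]-3-methoxy-6-(3-methylbut-2-enyl)-5-(triisopropylsilyloxy)cyclohexa-2,4-dien-1-one, racemic diastereomer mixture | O=C1C(C(O[Si](C)(C)C(C)(C)C)/C=C/c2ccc(OC)cc2)=C(OC)C=C(O[Si](C(C)C)(C(C)C)C(C)C)C1CC=C(C)C | intermediate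
18 | racemic 2-[(E)-1-(tert-butyldimethylsilyloxy)-3-(4-methoxyphenyl)prop-2-enyl]-3-methoxy-6-(3-methylbut-2-enyl)-5-(triisopropylsilyloxy)phenol | COc1ccc(/C=C/C(O[Si](C)(C)C(C)(C)C)c2c(OC)cc(O[Si](C(C)C)(C(C)C)C(C)C)c(CC=C(C)C)c2O)cc1 | intermediate
19 | racemic 4-[(E)-1-hydroxy-3-(4-methoxyphenyl)prop-2-enyl]-5-methoxy-2-(3-methylbut-2-enyl)benzene-1,3-diol | COc1ccc(/C=C/C(O)c2c(OC)cc(O)c(CC=C(C)C)c2O)cc1 | intermediate
20 | (E)-1-[2,4-dihydroxy-6-methoxy-3-(3-methylbut-2-enyl)phenyl]-3-(4-methoxyphenyl)prop-2-en-1-one | COc1ccc(/C=C/C(=O)c2c(OC)cc(O)c(CC=C(C)C)c2O)cc1 | intermediate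
21 | ortho-quinone methide (C8a carbonyl, exocyclic C4a=CH–CH=CMe2 turned towards it) | O=C1C=C(OC)C(C(=O)/C=C/c2ccc(OC)cc2)=C(O)/C1=C/C=C(C)C | intermediate
22 | (E)-1-(5-hydroxy-7-methoxy-2,2-dimethylchromen-6-yl)-3-(4-methoxyphenyl)prop-2-en-1-one | COc1ccc(/C=C/C(=O)c2c(OC)cc3c(c2O)C=CC(C)(C)O3)cc1 | target

## Step count and risks

Total step count: 9. Longest linear sequence: 6 steps (for example 1, 3, 6, 7, 8, 9).

**Step 6.**
- The new ortho-hydroxybenzyl silyl ether may lose silanol thermally, followed by electrocyclic closure of the phenol oxygen onto the styryl chain.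
- The hindered, inductively deactivated alkyne carbon may add to the ketene too slowly, so the vinylketene dimerises or acylates the product phenol.
- The prenyl group may rotate inward on ring opening, followed by a hydrogen shift.

The fallback gives up the benzannulation and buys ring A. It sets out from 10 and comes back at 20. 5-Methoxyresorcinol would be protected with MOMCl and iPr2NEt to give 1-methoxy-3,5-bis(methoxymethoxy)benzene F1. Directed ortho-lithiation with n-BuLi between the two methoxymethyl ethers, then prenyl bromide, would give 5-methoxy-1,3-bis(methoxymethoxy)-2-(3-methylbut-2-enyl)benzene F2. A second directed lithiation (n-BuLi, TMEDA) at either of the two equivalent positions between OMe and OMOM, then addition to 10, would give racemic (E)-1-[6-methoxy-2,4-bis(methoxymethoxy)-3-(3-methylbut-2-enyl)phenyl]-3-(4-methoxyphenyl)prop-2-en-1-ol F3. This carbinol has no free ortho phenol. MnO2 would oxidise it to (E)-1-[6-methoxy-2,4-bis(methoxymethoxy)-3-(3-methylbut-2-enyl)phenyl]-3-(4-methoxyphenyl)prop-2-en-1-one F4. HCl in MeOH would remove both acetals to reach 20.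

**Step 7.**
- The phenoxides formed first may expel the benzylic silanolate.
- The freed carbinol may undergo dehydrative ring closure during work-up or on the MnO2 surface in step 8.

The fallback never sets the carbinol free. It sets out from 18 and comes back at 20, passing by 19. The C5 hydroxyl would be capped with TBSCl, imidazole and DMAP in DMF to give racemic 1-(tert-butyldimethylsilyloxy)-2-[(E)-1-(tert-butyldimethylsilyloxy)-3-(4-methoxyphenyl)prop-2-enyl]-3-methoxy-6-(3-methylbut-2-enyl)-5-(triisopropylsilyloxy)benzene F5. DDQ in CH2Cl2 with pH 7 buffer would then oxidise the doubly activated allylic and benzylic silyl ether directly to the ketone. The prenyl group has no free neighbouring hydroxyl to cyclise onto at this stage. The product would be (E)-1-[2-(tert-butyldimethylsilyloxy)-6-methoxy-3-(3-methylbut-2-enyl)-4-(triisopropylsilyloxy)phenyl]-3-(4-methoxyphenyl)prop-2-en-1-one F6. Bu4NF would remove the two aryl silyl ethers to give 20.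

**Step 2.**
- Monolithium acetylide may disproportionate while the oxidation warms up.
- The ynolate may be silylated on carbon.
- The terminal silyl ynol ether may be lost by hydrolysis or evaporation during isolation.

The fallback replaces it by a known alkyl ynol ether and brings in the silyl group afterwards. It sets out from 2 and comes back at 8. tert-Butanol, KH and trichloroethylene would give (E)-1,2-dichlorovinyl tert-butyl ether F7. n-BuLi (2.2 equiv, −78 → −40 °C) followed by MeOH would give tert-butoxyethyne F8. Its [2+2] addition to the ketene from 2 and Et3N below room temperature would give racemic 3-tert-butoxy-4-(3-methylbut-2-enyl)cyclobut-2-en-1-one F9. TIPSOTf and 2,6-lutidine in CH2Cl2 would then silylate the carbonyl oxygen while the tert-butyl group leaves the other oxygen, as in the conversion of tert-butyl esters into silyl esters. The carbonyl and the enol ether change places, but C4 is bonded to both oxygenated carbons. The prenyl group therefore stays on the sp3 carbon and the compound formed is 8.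

## Further compounds

F1 | step 6 | 1-methoxy-3,5-bis(methoxymethoxy)benzene | COCOc1cc(OC)cc(OCOC)c1
F2 | step 6 | 5-methoxy-1,3-bis(methoxymethoxy)-2-(3-methylbut-2-enyl)benzene | COCOc1cc(OC)cc(OCOC)c1CC=C(C)C
F3 | step 6 | racemic (E)-1-[6-methoxy-2,4-bis(methoxymethoxy)-3-(3-methylbut-2-enyl)phenyl]-3-(4-methoxyphenyl)prop-2-en-1-ol | COCOc1cc(OC)c(C(O)/C=C/c2ccc(OC)cc2)c(OCOC)c1CC=C(C)C
F4 | step 6 | (E)-1-[6-methoxy-2,4-bis(methoxymethoxy)-3-(3-methylbut-2-enyl)phenyl]-3-(4-methoxyphenyl)prop-2-en-1-one | COCOc1cc(OC)c(C(=O)/C=C/c2ccc(OC)cc2)c(OCOC)c1CC=C(C)C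
F5 | step 7 | racemic 1-(tert-butyldimethylsilyloxy)-2-[(E)-1-(tert-butyldimethylsilyloxy)-3-(4-methoxyphenyl)prop-2-enyl]-3-methoxy-6-(3-methylbut-2-enyl)-5-(triisopropylsilyloxy)benzene | COc1ccc(/C=C/C(O[Si](C)(C)C(C)(C)C)c2c(OC)cc(O[Si](C(C)C)(C(C)C)C(C)C)c(CC=C(C)C)c2O[Si](C)(C)C(C)(C)C)cc1
F6 | step 7 | (E)-1-[2-(tert-butyldimethylsilyloxy)-6-methoxy-3-(3-methylbut-2-enyl)-4-(triisopropylsilyloxy)phenyl]-3-(4-methoxyphenyl)prop-2-en-1-one | COc1ccc(/C=C/C(=O)c2c(OC)cc(O[Si](C(C)C)(C(C)C)C(C)C)c(CC=C(C)C)c2O[Si](C)(C)C(C)(C)C)cc1
F7 | step 2 | (E)-1,2-dichlorovinyl tert-butyl ether | CC(C)(C)O/C(Cl)=C\Cl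
F8 | step 2 | tert-butoxyethyne | C#COC(C)(C)C
F9 | step 2 | racemic 3-tert-butoxy-4-(3-methylbut-2-enyl)cyclobut-2-en-1-one | CC(C)=CCC1C(=O)C=C1OC(C)(C)C
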